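Ring B, the cyclohexene, is cut at C6–C7 and C5–C10 (spiro[4.5]decane numbering; C5 is the spiro carbon shared with cyclopentane ring A). Read this way, C5 and C6 are the α- and carbonyl carbons of a cyclopentanecarbaldehyde and C7–C10 are methyl vinyl ketone, so one Stork enamine Michael addition–aldol condensation builds ring B and the quaternary spiro centre together, the large C1 side chain directing attack to the face of the C4 methyl. The aldehyde, carrying all three ring-A and side-chain stereocentres, comes from natural nepetalactone by convex-face hydrogenation; afterwards oxygen is installed at C9, the carbonyl is exchanged for the C8 methyl, and the ylidene butenolide is appended last.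

Key step: step 5

Remark: (4aS,7S,7aR)-nepetalactone, the main lactone of catnip oil, is taken as a purchasable starting material; all spiro compounds are named with one fixed numbering (C1 side-chain carbon, C4 ring-A methyl carbon, C5 spiro carbon, C6–C10 ring B with oxygen at C9).

Step 1
Reactants: 1 (4aS,7S,7aR)-nepetalactone
Product: 2 (4S,4aR,7S,7aR)-dihydronepetalactone
Conditions: H2 (3 atm), 5% Pd/C, EtOH, rt
Reagents that add atoms: none
Why: Heterogeneous syn-hydrogenation of the enol-ether C3=C4 bond should occur on the convex face of the cis-fused bicycle (the face of the two ring-fusion hydrogens), which sets C4 as S, the configuration of the side-chain methine of the target.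

Step 2
Reactants: 2 (4S,4aR,7S,7aR)-dihydronepetalactone
Product: 3 (1R,2R,5S)-2-[(2S)-1-hydroxypropan-2-yl]-N-methoxy-N,5-dimethylcyclopentane-1-carboxamide
Conditions: MeNH(OMe)·HCl, AlMe3, CH2Cl2, 0 °C → rt
Reagents that add atoms: N,O-dimethylhydroxylamine hydrochloride, CNOC.Cl
Why: Weinreb aminolysis of the lactone by the aluminium amide made in the flask opens the ring at the acyl carbon and frees the primary alcohol without touching a stereocentre.

Step 3
Reactants: 3 (1R,2R,5S)-2-[(2S)-1-hydroxypropan-2-yl]-N-methoxy-N,5-dimethylcyclopentane-1-carboxamide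
Product: 4 (1R,2R,5S)-2-[(2S)-1-{[tert-butyl(diphenyl)silyl]oxy}propan-2-yl]-N-methoxy-N,5-dimethylcyclopentane-1-carboxamide
Conditions: TBDPSCl, imidazole, DMF, rt
Reagents that add atoms: tert-butyl(chloro)diphenylsilane, CC(C)(C)[Si](Cl)(c1ccccc1)c1ccccc1
Why: Silylation of the primary alcohol stops relactonisation and makes the side chain the bulky group that shields one face in step 5.

Step 4
Reactants: 4 (1R,2R,5S)-2-[(2S)-1-{[tert-butyl(diphenyl)silyl]oxy}propan-2-yl]-N-methoxy-N,5-dimethylcyclopentane-1-carboxamide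
Product: 5 (1R,2R,5S)-2-[(2S)-1-{[tert-butyl(diphenyl)silyl]oxy}propan-2-yl]-5-methylcyclopentane-1-carbaldehyde
Conditions: DIBAL-H (i-Bu2AlH), THF, −78 °C; aq. Rochelle salt
Reagents that add atoms: none
Why: Hydride reduction of a Weinreb amide stops at the aldehyde through the chelated tetrahedral intermediate; epimerisation at C1 would be harmless because this carbon becomes trigonal in the next step.

Step 5
Reactants: 5 (1R,2R,5S)-2-[(2S)-1-{[tert-butyl(diphenyl)silyl]oxy}propan-2-yl]-5-methylcyclopentane-1-carbaldehyde; 6 methyl vinyl ketone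
Product: 9 (1R,4S,5S)-1-[(2S)-1-{[tert-butyl(diphenyl)silyl]oxy}propan-2-yl]-4-methylspiro[4.5]dec-6-en-8-one, via pyrrolidine enamine 7 (not isolated), via keto aldehyde 8 (not isolated)
Conditions: pyrrolidine, PhH, reflux (Dean–Stark); methyl vinyl ketone, rt → reflux; then AcOH/NaOAc/H2O, reflux
Reagents that add atoms: methyl vinyl ketone, C=CC(C)=O
Why: Condensation of 5 with pyrrolidine gives enamine 7, whose nucleophilic ring carbon (the future spiro C5) adds to the β-carbon of methyl vinyl ketone (bond C5–C10); buffered hydrolysis releases keto aldehyde 8, whose methyl-ketone enol attacks the aldehyde and loses water (bond C6–C7). The closest known reaction is the Robinson spiroannulation of α-branched cycloalkanecarbaldehydes with methyl vinyl ketone to 4,4-disubstituted cyclohex-2-enones. Ring B closes by a 6-(enolexo)-exo-trig aldol addition followed by E1cB dehydration. The only new stereocentre, spiro C5, is set in the Michael step by the resident C1 and C4 centres: the enamine should be attacked on the face anti to the large CH(CH3)CH2OTBDPS group at C1 and syn to the small C4 methyl, which puts C10 cis to that methyl as the target requires. The step needs this facial selectivity and C- over N-alkylation, which the bulky silyl ether and the reversibility of N-alkylation should secure; the aldol regiochemistry is unambiguous because the aldehyde carbon has no α-hydrogen left and only the methyl terminus can give a six-membered ring.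

Step 6
Reactants: 9 (1R,4S,5S)-1-[(2S)-1-{[tert-butyl(diphenyl)silyl]oxy}propan-2-yl]-4-methylspiro[4.5]dec-6-en-8-one
Product: 11 (1R,4S,5S,9S)-9-{[tert-butyl(dimethyl)silyl]oxy}-1-[(2S)-1-{[tert-butyl(diphenyl)silyl]oxy}propan-2-yl]-4-methylspiro[4.5]dec-6-en-8-one, via silyl dienol ether 10 (not isolated)
Conditions: TBSOTf, Et3N, CH2Cl2, 0 °C; crude, then mCPBA, CH2Cl2/hexane, −20 °C → rt
Reagents that add atoms: tert-butyldimethylsilyl trifluoromethanesulfonate, CC(C)(C)[Si](C)(C)OS(=O)(=O)C(F)(F)F; 3-chloroperbenzoic acid, OOC(=O)c1cccc(Cl)c1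
Why: Soft enolisation can only occur toward C9 (C5 is quaternary) and Rubottom oxidation of the resulting 2-silyloxy diene (epoxidation of the electron-rich enol-ether bond, then silyl migration) gives the α'-silyloxy enone; the peracid should approach C9 from the ring-B face flanked by the C1 hydrogen and not from the face flanked by the C4 methyl, which gives 9S.

Step 7
Reactants: 11 (1R,4S,5S,9S)-9-{[tert-butyl(dimethyl)silyl]oxy}-1-[(2S)-1-{[tert-butyl(diphenyl)silyl]oxy}propan-2-yl]-4-methylspiro[4.5]dec-6-en-8-one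
Product: 13 (1R,4S,5S,9S)-9-{[tert-butyl(dimethyl)silyl]oxy}-1-[(2S)-1-{[tert-butyl(diphenyl)silyl]oxy}propan-2-yl]-4-methylspiro[4.5]dec-7-en-8-yl trifluoromethanesulfonate, via lithium enolate 12 (not isolated)
Conditions: L-Selectride (LiBH(s-Bu)3), THF, −78 °C; then PhNTf2, −78 °C → rt
Reagents that add atoms: N-phenylbis(trifluoromethanesulfonimide), O=S(=O)(N(c1ccccc1)S(=O)(=O)C(F)(F)F)C(F)(F)F
Why: Conjugate reduction of the β-monosubstituted enone by the bulky borohydride gives the enolate regiospecifically at C7=C8, and O-sulfonylation fixes it as the enol triflate; C9 is never enolised and keeps its configuration.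

Step 8
Reactants: 13 (1R,4S,5S,9S)-9-{[tert-butyl(dimethyl)silyl]oxy}-1-[(2S)-1-{[tert-butyl(diphenyl)silyl]oxy}propan-2-yl]-4-methylspiro[4.5]dec-7-en-8-yl trifluoromethanesulfonate
Product: 14 tert-butyl({(1R,4S,5S,9S)-1-[(2S)-1-{[tert-butyl(diphenyl)silyl]oxy}propan-2-yl]-4,8-dimethylspiro[4.5]dec-7-en-9-yl}oxy)dimethylsilane
Conditions: MeZnCl, Pd(PPh3)4 (5 mol%), THF, 50 °C
Reagents that add atoms: methylzinc chloride, C[Zn]Cl
Why: Negishi cross-coupling of the enol triflate installs the C8 methyl group with the double bond held at C7=C8.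

Step 9
Reactants: 14 tert-butyl({(1R,4S,5S,9S)-1-[(2S)-1-{[tert-butyl(diphenyl)silyl]oxy}propan-2-yl]-4,8-dimethylspiro[4.5]dec-7-en-9-yl}oxy)dimethylsilane
Product: 15 (1R,4S,5S,9S)-1-[(2S)-1-hydroxypropan-2-yl]-4,8-dimethylspiro[4.5]dec-7-en-9-ol
Conditions: TBAF (n-Bu4NF), THF, rt
Reagents that add atoms: none
Why: Fluoride cleaves both silyl ethers in one operation and leaves all stereocentres untouched.

Step 10
Reactants: 15 (1R,4S,5S,9S)-1-[(2S)-1-hydroxypropan-2-yl]-4,8-dimethylspiro[4.5]dec-7-en-9-ol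
Product: 16 (2S)-2-[(1R,4S,5S,9S)-9-hydroxy-4,8-dimethylspiro[4.5]dec-7-en-1-yl]propanal
Conditions: TEMPO (10 mol%), PhI(OAc)2, CH2Cl2, rt
Reagents that add atoms: none
Why: The oxoammonium oxidant reacts with the unhindered primary alcohol well before the hindered secondary allylic one, and the neutral medium should keep the α-methine of the new aldehyde from epimerising.

Step 11
Reactants: 16 (2S)-2-[(1R,4S,5S,9S)-9-hydroxy-4,8-dimethylspiro[4.5]dec-7-en-1-yl]propanal; 17 3-phenylpropanoyl chloride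
Product: 18 (1R,4S,5S,9S)-4,8-dimethyl-1-[(2S)-1-oxopropan-2-yl]spiro[4.5]dec-7-en-9-yl 3-phenylpropanoate
Conditions: pyridine, DMAP (cat.), CH2Cl2, 0 °C
Reagents that add atoms: 3-phenylpropanoyl chloride, O=C(Cl)CCc1ccccc1
Why: DMAP-catalysed acylation esterifies the C9 alcohol with retention, and the cold, weakly basic medium should leave the aldehyde and its α-stereocentre alone.

Step 12
Reactants: 18 (1R,4S,5S,9S)-4,8-dimethyl-1-[(2S)-1-oxopropan-2-yl]spiro[4.5]dec-7-en-9-yl 3-phenylpropanoate; 19 3-methylfuran-2(5H)-one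
Product: 22 (1R,4S,5S,9S)-4,8-dimethyl-1-[(1Z,2S)-1-(4-methyl-5-oxofuran-2(5H)-ylidene)propan-2-yl]spiro[4.5]dec-7-en-9-yl 3-phenylpropanoate (CNP0260277.1), via silyloxyfuran 20 (not isolated), via silylated aldol adduct 21 (not isolated)
Conditions: 19, TBSOTf, i-Pr2NEt, CH2Cl2, 0 °C; 18, −78 °C; then DBU, −78 °C → rt
Reagents that add atoms: 3-methylfuran-2(5H)-one, CC1=CCOC1=O
Why: One-pot vinylogous Mukaiyama aldol addition of the silyloxyfuran made in the flask (through its C5) to the aldehyde, then E1cB loss of silanolate from the acidic γ-position, should give the more stable Z-ylidene butenolide with the alkyl group cis to the ring oxygen.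

Compound list
1 | (4aS,7S,7aR)-nepetalactone, (4aS,7S,7aR)-4,7-dimethyl-5,6,7,7a-tetrahydrocyclopenta[c]pyran-1(4aH)-one | C[C@H]1CC[C@H]2[C@@H]1C(=O)OC=C2C | starting material
2 | (4S,4aR,7S,7aR)-dihydronepetalactone, 4,7-dimethylhexahydrocyclopenta[c]pyran-1(3H)-one | C[C@H]1CC[C@H]2[C@@H]1C(=O)OC[C@H]2C | intermediate
3 | (1R,2R,5S)-2-[(2S)-1-hydroxypropan-2-yl]-N-methoxy-N,5-dimethylcyclopentane-1-carboxamide | C[C@H]1CC[C@H]([C@H](C)CO)[C@@H]1C(=O)N(C)OC | intermediate
4 | (1R,2R,5S)-2-[(2S)-1-{[tert-butyl(diphenyl)silyl]oxy}propan-2-yl]-N-methoxy-N,5-dimethylcyclopentane-1-carboxamide | C[C@H]1CC[C@H]([C@H](C)CO[Si](c2ccccc2)(c2ccccc2)C(C)(C)C)[C@@H]1C(=O)N(C)OC | intermediate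
5 | (1R,2R,5S)-2-[(2S)-1-{[tert-butyl(diphenyl)silyl]oxy}propan-2-yl]-5-methylcyclopentane-1-carbaldehyde | C[C@H]1CC[C@H]([C@H](C)CO[Si](c2ccccc2)(c2ccccc2)C(C)(C)C)[C@@H]1C=O | intermediate
6 | methyl vinyl ketone (but-3-en-2-one) | C=CC(C)=O | starting material
7 | pyrrolidine enamine of 5, 1-{(E)-[(2R,5S)-2-[(2S)-1-{[tert-butyl(diphenyl)silyl]oxy}propan-2-yl]-5-methylcyclopentylidene]methyl}pyrrolidine | C[C@H]1CC[C@H]([C@H](C)CO[Si](c2ccccc2)(c2ccccc2)C(C)(C)C)/C1=C/N1CCCC1 | intermediate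
8 | (1R,2R,5S)-2-[(2S)-1-{[tert-butyl(diphenyl)silyl]oxy}propan-2-yl]-5-methyl-1-(3-oxobutyl)cyclopentane-1-carbaldehyde | C[C@H]1CC[C@H]([C@H](C)CO[Si](c2ccccc2)(c2ccccc2)C(C)(C)C)[C@@]1(C=O)CCC(C)=O | intermediate
9 | (1R,4S,5S)-1-[(2S)-1-{[tert-butyl(diphenyl)silyl]oxy}propan-2-yl]-4-methylspiro[4.5]dec-6-en-8-one | C[C@H](CO[Si](c1ccccc1)(c1ccccc1)C(C)(C)C)[C@H]1CC[C@H](C)[C@@]12C=CC(=O)CC2 | intermediate
10 | tert-butyl({(1R,4S,5S)-1-[(2S)-1-{[tert-butyl(diphenyl)silyl]oxy}propan-2-yl]-4-methylspiro[4.5]deca-6,8-dien-8-yl}oxy)dimethylsilane | C[C@H](CO[Si](c1ccccc1)(c1ccccc1)C(C)(C)C)[C@H]1CC[C@H](C)[C@@]12C=CC(O[Si](C)(C)C(C)(C)C)=CC2 | intermediate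
11 | (1R,4S,5S,9S)-9-{[tert-butyl(dimethyl)silyl]oxy}-1-[(2S)-1-{[tert-butyl(diphenyl)silyl]oxy}propan-2-yl]-4-methylspiro[4.5]dec-6-en-8-one | C[C@H](CO[Si](c1ccccc1)(c1ccccc1)C(C)(C)C)[C@H]1CC[C@H](C)[C@@]12C=CC(=O)[C@@H](O[Si](C)(C)C(C)(C)C)C2 | intermediate
12 | lithium (1R,4S,5S,9S)-9-{[tert-butyl(dimethyl)silyl]oxy}-1-[(2S)-1-{[tert-butyl(diphenyl)silyl]oxy}propan-2-yl]-4-methylspiro[4.5]dec-7-en-8-olate | C[C@H](CO[Si](c1ccccc1)(c1ccccc1)C(C)(C)C)[C@H]1CC[C@H](C)[C@@]12CC=C([O-])[C@@H](O[Si](C)(C)C(C)(C)C)C2.[Li+] | intermediate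
13 | (1R,4S,5S,9S)-9-{[tert-butyl(dimethyl)silyl]oxy}-1-[(2S)-1-{[tert-butyl(diphenyl)silyl]oxy}propan-2-yl]-4-methylspiro[4.5]dec-7-en-8-yl trifluoromethanesulfonate | C[C@H](CO[Si](c1ccccc1)(c1ccccc1)C(C)(C)C)[C@H]1CC[C@H](C)[C@@]12CC=C(OS(=O)(=O)C(F)(F)F)[C@@H](O[Si](C)(C)C(C)(C)C)C2 | intermediate
14 | tert-butyl({(1R,4S,5S,9S)-1-[(2S)-1-{[tert-butyl(diphenyl)silyl]oxy}propan-2-yl]-4,8-dimethylspiro[4.5]dec-7-en-9-yl}oxy)dimethylsilane | C[C@H](CO[Si](c1ccccc1)(c1ccccc1)C(C)(C)C)[C@H]1CC[C@H](C)[C@@]12CC=C(C)[C@@H](O[Si](C)(C)C(C)(C)C)C2 | intermediate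
15 | (1R,4S,5S,9S)-1-[(2S)-1-hydroxypropan-2-yl]-4,8-dimethylspiro[4.5]dec-7-en-9-ol | C[C@H](CO)[C@H]1CC[C@H](C)[C@@]12CC=C(C)[C@@H](O)C2 | intermediate
16 | (2S)-2-[(1R,4S,5S,9S)-9-hydroxy-4,8-dimethylspiro[4.5]dec-7-en-1-yl]propanal | C[C@H](C=O)[C@H]1CC[C@H](C)[C@@]12CC=C(C)[C@@H](O)C2 | intermediate
17 | 3-phenylpropanoyl chloride | O=C(Cl)CCc1ccccc1 | starting material
18 | (1R,4S,5S,9S)-4,8-dimethyl-1-[(2S)-1-oxopropan-2-yl]spiro[4.5]dec-7-en-9-yl 3-phenylpropanoate | C[C@H](C=O)[C@H]1CC[C@H](C)[C@@]12CC=C(C)[C@@H](OC(=O)CCc3ccccc3)C2 | intermediate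
19 | 3-methylfuran-2(5H)-one | CC1=CCOC1=O | starting material
20 | tert-butyldimethyl[(3-methylfuran-2-yl)oxy]silane | Cc1ccoc1O[Si](C)(C)C(C)(C)C | intermediate
21 | (1R,4S,5S,9S)-1-[(2S)-1-{[tert-butyl(dimethyl)silyl]oxy}-1-(4-methyl-5-oxo-2,5-dihydrofuran-2-yl)propan-2-yl]-4,8-dimethylspiro[4.5]dec-7-en-9-yl 3-phenylpropanoate (mixture at the two new centres, both removed in the elimination) | C[C@H](C(O[Si](C)(C)C(C)(C)C)C1OC(=O)C(C)=C1)[C@H]1CC[C@H](C)[C@@]12CC=C(C)[C@@H](OC(=O)CCc3ccccc3)C2 | intermediate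
22 | (1R,4S,5S,9S)-4,8-dimethyl-1-[(1Z,2S)-1-(4-methyl-5-oxofuran-2(5H)-ylidene)propan-2-yl]spiro[4.5]dec-7-en-9-yl 3-phenylpropanoate (CNP0260277.1) | CC1=C/C(=C/[C@@H](C)[C@H]2CC[C@H](C)[C@@]23CC=C(C)[C@@H](OC(=O)CCc2ccccc2)C3)OC1=O | target

Total step count: 12. Longest linear sequence: 12 steps (1 → 22).

Steps most likely to fail

Step 5: the Michael addition may show poor facial selectivity, so that the spiro centre forms as a mixture. The fallback sets out from 2 and comes back at 9, and lets the rigid cis-fused lactone choose the face. Deprotonation of 2 with LDA (THF/DMPU, −78 °C) and alkylation with 2-(2-iodoethyl)-2-methyl-1,3-dioxolane should give, by attack on the convex face, (4S,4aR,7S,7aR)-4,7-dimethyl-7a-[2-(2-methyl-1,3-dioxolan-2-yl)ethyl]hexahydrocyclopenta[c]pyran-1(3H)-one F1. Reduction with i-Bu2AlH (CH2Cl2, −78 °C) gives the lactol, 4,7-dimethyl-7a-[2-(2-methyl-1,3-dioxolan-2-yl)ethyl]octahydrocyclopenta[c]pyran-1-ol F2. TsOH in wet acetone, then KOH/MeOH, unmasks the methyl ketone and closes ring B by aldol condensation to (1R,4S,5S)-1-[(2S)-1-hydroxypropan-2-yl]-4-methylspiro[4.5]dec-6-en-8-one F3. This hydroxy enone may rest partly as its internal oxa-Michael adduct, which should reopen under base. TBDPSCl/imidazole then gives 9.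

Step 6: the peracid may attack both faces of the dienol ether, so that C9 is oxygenated with poor facial selectivity. The fallback sets out from 15, carried forward as whatever mixture of C9 epimers results, and comes back to 15 as the single 9S epimer. MnO2 (CH2Cl2, rt) oxidises only the allylic alcohol, to (1R,4S,5S)-1-[(2S)-1-hydroxypropan-2-yl]-4,8-dimethylspiro[4.5]dec-7-en-9-one F4. Reduction with BH3·SMe2 and (R)-2-methyl-CBS-oxazaborolidine (the catalyst enantiomer predicted when the C7=C8 flank acts as the large group) then sets C9 under reagent control and returns 15.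

Step 12: the amidine base may epimerise the side-chain methine through the extended furanolate or erode the Z geometry, and the silyl triflate may ionise the allylic ester. The fallback sets out from 16 and comes back at 22, and closes the butenolide without strong base. Dimethyl (1-diazo-2-oxopropyl)phosphonate with K2CO3 in MeOH at 0 °C (Ohira–Bestmann homologation) converts 16 into (1R,4S,5S,9S)-1-[(2S)-but-3-yn-2-yl]-4,8-dimethylspiro[4.5]dec-7-en-9-ol F5. Acylation with 17 (pyridine, DMAP) gives (1R,4S,5S,9S)-1-[(2S)-but-3-yn-2-yl]-4,8-dimethylspiro[4.5]dec-7-en-9-yl 3-phenylpropanoate F6. Separately, propargyl alcohol is treated with MeMgBr/CuI and then I2 to give (Z)-3-iodo-2-methylprop-2-en-1-ol F7, which is oxidised (MnO2, then NaClO2) to (Z)-3-iodo-2-methylacrylic acid F8. Pd(PPh3)2Cl2/CuI/Et3N in MeCN at rt then joins F6 and F8 by Sonogashira coupling followed by 5-exo-dig lactonisation, which should give 22 directly as the Z isomer.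

Further compounds
F1 | step 5 | (4S,4aR,7S,7aR)-4,7-dimethyl-7a-[2-(2-methyl-1,3-dioxolan-2-yl)ethyl]hexahydrocyclopenta[c]pyran-1(3H)-one | C[C@H]1CC[C@H]2[C@]1(CCC1(C)OCCO1)C(=O)OC[C@H]2C
F2 | step 5 | (4S,4aR,7S,7aR)-4,7-dimethyl-7a-[2-(2-methyl-1,3-dioxolan-2-yl)ethyl]octahydrocyclopenta[c]pyran-1-ol (lactol, either anomer) | C[C@H]1CC[C@H]2[C@]1(CCC1(C)OCCO1)C(O)OC[C@H]2C
F3 | step 5 | (1R,4S,5S)-1-[(2S)-1-hydroxypropan-2-yl]-4-methylspiro[4.5]dec-6-en-8-one | C[C@H](CO)[C@H]1CC[C@H](C)[C@@]12C=CC(=O)CC2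
F4 | step 6 | (1R,4S,5S)-1-[(2S)-1-hydroxypropan-2-yl]-4,8-dimethylspiro[4.5]dec-7-en-9-one | C[C@H](CO)[C@H]1CC[C@H](C)[C@@]12CC=C(C)C(=O)C2
F5 | step 12 | (1R,4S,5S,9S)-1-[(2S)-but-3-yn-2-yl]-4,8-dimethylspiro[4.5]dec-7-en-9-ol | C[C@H](C#C)[C@H]1CC[C@H](C)[C@@]12CC=C(C)[C@@H](O)C2
F6 | step 12 | (1R,4S,5S,9S)-1-[(2S)-but-3-yn-2-yl]-4,8-dimethylspiro[4.5]dec-7-en-9-yl 3-phenylpropanoate | C[C@H](C#C)[C@H]1CC[C@H](C)[C@@]12CC=C(C)[C@@H](OC(=O)CCc3ccccc3)C2
F7 | step 12 | (Z)-3-iodo-2-methylprop-2-en-1-ol | OC/C(C)=C\I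
F8 | step 12 | (Z)-3-iodo-2-methylacrylic acid | OC(=O)/C(C)=C\I
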